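**Retrosynthetic overview**
1. Target 12 ⇒ diene diol 9 + angelic acid 10: the ester C6–O bond is made last, on the secondary 6α-OH; the tertiary 8α-OH stays free.
2. 9 ⇒ enal 6 ⇒ lactol 3: C14=C15 by Wittig methylenation, C12=C13 (E) by a stabilised-ylide Wittig on the lactol.
3. 3 ⇒ 6α-hydroxysclareolide 2: partial reduction of the γ-lactone.
4. 2 ⇒ (+)-sclareolide 1: direct C6–H → C6–O hydroxylation with retention (key step, new enzyme variant); this sets C6.
5. Rings: rings A and B with C5, C8, C9 and C10 are taken intact from 1. No carbocycle is formed; the lactone ring of 1 is only opened (step 3).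

Assumption: the SMILES is read as the normal-labdane enantiomer (5S,6S,8R,9R,10S; labdane numbering, C20 methyl β), i.e. 6α-angeloyloxy-(12E)-labda-12,14-dien-8α-ol, whose C5, C8, C9 and C10 match (+)-sclareolide.

**Step 1**
Reactants: 1 (+)-sclareolide
Product: 2 6α-hydroxysclareolide
Conditions: engineered cytochrome P450 BM3 variant (heme b enzyme, iron cofactor C34H32FeN4O4; E. coli lysate, ca. 0.2 mol%), NADP+ (cat.), D-glucose (1.5 equiv), glucose dehydrogenase, air, KH2PO4/K2HPO4 buffer pH 8.0, 5% EtOH, 25 °C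
Reagents that add atoms: dioxygen, O=O
Why: Proposed new method: a P450 BM3 variant, evolved by iterative saturation mutagenesis at six heme-pocket positions (valine 78, alanine 82, phenylalanine 87, isoleucine 263, alanine 328 and leucine 437) from a parent that already accepts sclareolide, is designed to bind 1 edge-on (lactone carbonyl hydrogen-bonded toward the channel mouth, gem-dimethyl group wedged away from iron) so that the exposed equatorial 6α–H is the only reactive C–H over the ferryl oxygen (the neighbouring 4α-methyl C–H bonds are primary, the C7–H bonds are inductively deactivated by the C8 oxygen, and 6β–H is buried under three syn-axial methyls); hydrogen-atom abstraction by the tetravalent iron-oxo porphyrin radical cation followed by oxygen rebound faster than radical inversion forms the C6–O bond with retention and gives the 6α (6S) alcohol, the closest known reaction type being P450 BM3-variant C–H hydroxylation of sclareolide at C3 and whole-cell fungal hydroxylation of labdane diterpenoids.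

**Step 2**
Reactants: 2 6α-hydroxysclareolide
Product: 3 6α-hydroxysclareolide lactol (C12 anomers)
Conditions: i-Bu2AlH (2.3 equiv), CH2Cl2, −78 °C; then aq. KNaC4H4O6 (potassium sodium tartrate)
Reagents that add atoms: none
Why: Partial lactone-to-lactol reduction: the tetrahedral aluminium hemiacetal is stable at −78 °C until work-up, the free 6-OH only consumes one extra hydride equivalent as its aluminium alkoxide, and no ring stereocentre is touched (the C12 anomer mixture is erased in step 3).

**Step 3**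
Reactants: 3 6α-hydroxysclareolide lactol; 4 2-(triphenylphosphoranylidene)propanal
Product: 6 (12E)-6α,8α-dihydroxy-15-norlabd-12-en-14-al, via open-chain hydroxy aldehyde 5 (not isolated)
Conditions: 4 (2.0 equiv), PhCO2H (10 mol%), toluene, 100 °C
Reagents that add atoms: 2-(triphenylphosphoranylidene)propanal (4), CC(C=O)=P(c1ccccc1)(c1ccccc1)c1ccccc1
Why: Wittig olefination of the ring-opened aldehyde tautomer with a formyl-stabilised ylide, which under reversible addition places the chain trans to the formyl group and so should give the (E)-2-methyl enal with high selectivity (typically above 95:5 for this ylide); no stereocentre changes.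

**Step 4**
Reactants: 6 (12E)-6α,8α-dihydroxy-15-norlabd-12-en-14-al; 7 methyltriphenylphosphonium bromide
Product: 9 (12E)-labda-12,14-diene-6α,8α-diol, via methylidenetriphenylphosphorane 8 (not isolated)
Conditions: 7 (4 equiv), KOt-Bu (3.8 equiv), THF, 0 °C; then 6, −78 → 0 °C
Reagents that add atoms: methyltriphenylphosphonium bromide (7), C[P+](c1ccccc1)(c1ccccc1)c1ccccc1.[Br-]
Why: Wittig methylenation with excess non-stabilised ylide (both hydroxyls tolerated) converts CHO into the terminal vinyl group at low temperature without touching the 12E trisubstituted alkene or any stereocentre.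

**Step 5**
Reactants: 9 (12E)-labda-12,14-diene-6α,8α-diol; 10 angelic acid
Product: 12 (12E)-8α-hydroxylabda-12,14-dien-6α-yl angelate (target CNP0582767.1), via angelic 2,4,6-trichlorobenzoic anhydride 11 (not isolated)
Conditions: 10 (3 equiv), 2,4,6-Cl3C6H2COCl (3 equiv), Et3N (6 equiv), toluene, rt, 2 h; then 9, 80 °C (no DMAP, trace BHT)
Reagents that add atoms: angelic acid (10), C/C=C(/C)C(=O)O
Why: Yamaguchi-type mixed-anhydride esterification: the two ortho chlorines shield the aroyl carbonyl so the secondary 6α-OH attacks the angeloyl carbonyl, the tertiary 8α-OH is too hindered to react, DMAP-free amine-buffered conditions are those known to keep the (Z)-geometry of angelates, and C6 is retained because the alcohol C–O bond is not broken.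

**Compound list**
1 | (+)-sclareolide, (3aR,5aS,9aS,9bR)-3a,6,6,9a-tetramethyldecahydronaphtho[2,1-b]furan-2(1H)-one (13,14,15,16-tetranorlabdan-12,8α-olide) | O=C1C[C@@H]2[C@@]3(C)CCCC(C)(C)[C@@H]3CC[C@@]2(C)O1 | starting material
2 | 6α-hydroxysclareolide, (3aR,5S,5aS,9aS,9bR)-5-hydroxy-3a,6,6,9a-tetramethyldecahydronaphtho[2,1-b]furan-2(1H)-one (equatorial OH on the α face, same side as H-5 and H-9) | O=C1C[C@@H]2[C@@]3(C)CCCC(C)(C)[C@@H]3[C@@H](O)C[C@@]2(C)O1 | intermediate
3 | 6α-hydroxysclareolide lactol, 8α,12-epoxy-13,14,15,16-tetranorlabdane-6α,12-diol (5S,6S,8R,9R,10S; C12 anomer mixture) | OC1C[C@@H]2[C@@]3(C)CCCC(C)(C)[C@@H]3[C@@H](O)C[C@@]2(C)O1 | intermediate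
4 | 2-(triphenylphosphoranylidene)propanal | CC(C=O)=P(c1ccccc1)(c1ccccc1)c1ccccc1 | starting material
5 | 6α,8α-dihydroxy-13,14,15,16-tetranorlabdan-12-al (open-chain tautomer of 3; 5S,6S,8R,9R,10S) | O=CC[C@@H]1[C@@]2(C)CCCC(C)(C)[C@@H]2[C@@H](O)C[C@@]1(C)O | intermediate
6 | (12E)-6α,8α-dihydroxy-15-norlabd-12-en-14-al (5S,6S,8R,9R,10S; side chain CH2–CH=C(CH3)–CHO, CHO trans to C11) | O=C/C(C)=C/C[C@@H]1[C@@]2(C)CCCC(C)(C)[C@@H]2[C@@H](O)C[C@@]1(C)O | intermediate
7 | methyltriphenylphosphonium bromide | C[P+](c1ccccc1)(c1ccccc1)c1ccccc1.[Br-] | starting material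
8 | methylidenetriphenylphosphorane | C=P(c1ccccc1)(c1ccccc1)c1ccccc1 | intermediate
9 | (12E)-labda-12,14-diene-6α,8α-diol (5S,6S,8R,9R,10S) | C=C/C(C)=C/C[C@@H]1[C@@]2(C)CCCC(C)(C)[C@@H]2[C@@H](O)C[C@@]1(C)O | intermediate
10 | angelic acid, (2Z)-2-methylbut-2-enoic acid | C/C=C(/C)C(=O)O | starting material
11 | angelic 2,4,6-trichlorobenzoic anhydride (Z) | C/C=C(/C)C(=O)OC(=O)c1c(Cl)cc(Cl)cc1Cl | intermediate
12 | (12E)-8α-hydroxylabda-12,14-dien-6α-yl (2Z)-2-methylbut-2-enoate (5S,6S,8R,9R,10S), CNP0582767.1 | C=C/C(C)=C/C[C@@H]1[C@@]2(C)CCCC(C)(C)[C@@H]2[C@@H](OC(=O)/C(C)=C\C)C[C@@]1(C)O | target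

**Totals**
Total step count: 5. Longest linear sequence: 5 steps (1 → 2 → 3 → 6 → 9 → 12).

**Three steps most likely to fail**

Step 1 (proposed enzymatic C6α-hydroxylation). The evolved variant may not override the innate ring-A preference (C2/C3) or may over-oxidise to the 6-ketone. The fallback uses known reaction types, sets out from 1 and comes back to the route at 2. Acid methanolysis with dehydration (H2SO4, MeOH, reflux) gives methyl 13,14,15,16-tetranorlabd-7-en-12-oate F1, which is separated from its double-bond isomers on AgNO3-impregnated silica. Allylic oxidation (CrO3, 3,5-dimethylpyrazole, CH2Cl2, −20 °C) gives the enone methyl 6-oxo-13,14,15,16-tetranorlabd-7-en-12-oate F2. Nucleophilic epoxidation (H2O2, NaOH, MeOH, 0 °C) from the α face, away from the C20 methyl, gives methyl 7α,8α-epoxy-6-oxo-13,14,15,16-tetranorlabdan-12-oate F3 and sets the 8α C–O bond. Reductive cleavage of the C7–O bond next to the ketone (SmI2, THF/MeOH, −78 °C) gives methyl 8α-hydroxy-6-oxo-13,14,15,16-tetranorlabdan-12-oate F4, which lactonises under mild acid (pyridinium p-toluenesulfonate cat., benzene, 50 °C) to 6-oxosclareolide F5. An equilibrating Meerwein–Ponndorf–Verley reduction (Al(Oi-Pr)3, i-PrOH, reflux, mildly acidic work-up) then gives the thermodynamically preferred equatorial 6α-alcohol 2, because the axial 6β-epimer suffers three syn-axial methyl contacts.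

Step 3 (Wittig on the lactol). The open-chain aldehyde population is low, and the tertiary 8α-OH can add to the new enal (oxa-Michael closure to a tetrahydrofuran). The fallback avoids any Michael acceptor, sets out from 3 and comes back to the route at 9, replacing steps 3 and 4. Ohira–Bestmann homologation of the lactol (dimethyl (1-diazo-2-oxopropyl)phosphonate, K2CO3, MeOH, rt) gives the propargyl compound 14,15,16-trinorlabd-12-yne-6α,8α-diol F6. C-methylation of its lithium acetylide (n-BuLi 3.2 equiv, then MeI 1.05 equiv, THF/DMPU, −78 → 0 °C; the acetylide carbon is the most nucleophilic site) gives the but-2-ynyl compound 14,15-dinorlabd-12-yne-6α,8α-diol F7. Hydrozirconation with excess Cp2Zr(H)Cl (syn addition, zirconium equilibrating to the methyl-bearing carbon C13) and iodinolysis with retention give (12E)-13-iodo-14,15-dinorlabd-12-ene-6α,8α-diol F8. Suzuki–Miyaura coupling with potassium vinyltrifluoroborate K[CH2=CHBF3] (PdCl2(dppf), Cs2CO3, THF/H2O, 70 °C) proceeds with retention of alkene geometry and gives 9.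

Step 5 (angeloylation). The 6α-OH is hindered (peri to the 4α-methyl), and forcing conditions risk angelate → tiglate isomerisation. The fallback builds the Z-alkene on the ester, sets out from 9 and comes back to the route at 12. Acylation of the 6α-OH with 2-[bis(2,2,2-trifluoroethoxy)phosphoryl]propanoic acid (EDC·HCl, DMAP, CH2Cl2, rt) gives (12E)-8α-hydroxylabda-12,14-dien-6α-yl 2-[bis(2,2,2-trifluoroethoxy)phosphoryl]propanoate F9. Still–Gennari olefination with acetaldehyde (KN(SiMe3)2 1.05 equiv, 18-crown-6, THF, −78 °C) then forms the (Z)-2-methylbut-2-enoate, i.e. 12.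

**Further compounds**
F1 | step 1 | methyl 13,14,15,16-tetranorlabd-7-en-12-oate | COC(=O)C[C@@H]1[C@@]2(C)CCCC(C)(C)[C@@H]2CC=C1C
F2 | step 1 | methyl 6-oxo-13,14,15,16-tetranorlabd-7-en-12-oate | COC(=O)C[C@@H]1[C@@]2(C)CCCC(C)(C)[C@@H]2C(=O)C=C1C
F3 | step 1 | methyl 7α,8α-epoxy-6-oxo-13,14,15,16-tetranorlabdan-12-oate | COC(=O)C[C@@H]1[C@@]2(C)CCCC(C)(C)[C@@H]2C(=O)[C@H]3O[C@@]13C
F4 | step 1 | methyl 8α-hydroxy-6-oxo-13,14,15,16-tetranorlabdan-12-oate | COC(=O)C[C@@H]1[C@@]2(C)CCCC(C)(C)[C@@H]2C(=O)C[C@@]1(C)O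
F5 | step 1 | 6-oxosclareolide (6-oxo-13,14,15,16-tetranorlabdan-12,8α-olide) | O=C1C[C@@H]2[C@@]3(C)CCCC(C)(C)[C@@H]3C(=O)C[C@@]2(C)O1
F6 | step 3 | 14,15,16-trinorlabd-12-yne-6α,8α-diol | C#CC[C@@H]1[C@@]2(C)CCCC(C)(C)[C@@H]2[C@@H](O)C[C@@]1(C)O
F7 | step 3 | 14,15-dinorlabd-12-yne-6α,8α-diol | CC#CC[C@@H]1[C@@]2(C)CCCC(C)(C)[C@@H]2[C@@H](O)C[C@@]1(C)O
F8 | step 3 | (12E)-13-iodo-14,15-dinorlabd-12-ene-6α,8α-diol | C/C(I)=C\C[C@@H]1[C@@]2(C)CCCC(C)(C)[C@@H]2[C@@H](O)C[C@@]1(C)O
F9 | step 5 | (12E)-8α-hydroxylabda-12,14-dien-6α-yl 2-[bis(2,2,2-trifluoroethoxy)phosphoryl]propanoate | C=C/C(C)=C/C[C@@H]1[C@@]2(C)CCCC(C)(C)[C@@H]2[C@@H](OC(=O)C(C)P(=O)(OCC(F)(F)F)OCC(F)(F)F)C[C@@]1(C)O
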